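## Analysis of the target

Compound 36 is a Diels–Alder-type hetero-dimer of two sesquiterpene lactones: an upper guaianolide (C1–C15) and a lower 1,10-seco-eudesmanolide (primed locants). The halves share a bicyclo[2.2.1]heptene made of C1, C2, C3, C4=C5, C11' and C13'; C11' is also the spiro carbon of the lower γ-lactone and C1 is a quaternary bridgehead. The seven-membered guaiane ring (C1, C5–C10) is annulated at C1–C5 and carries the trans-fused α-methylene lactone at C7/C8 and the methyl-bearing C10. The lower half is a cyclohexene with a tetrasubstituted alkene, a cis-fused lactone at C7'/C8', a free allylic hydroxyl at C6' and the acetoxy side chain.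

There are eleven stereocentres. C4', C6', C7' and C8' come with the lower half; C7/C8 are a trans pair. C1, C3 and C11' arise together, with the lactone carbonyl C12' on the side of the one-carbon bridge (exo) and with C3 on the same face of the lower lactone as C6'. The acetoxy group on the bridge carbon C2 points over C4=C5, and the C10 methyl lies on the face of the C2 bridge.

Sensitive functions are the α-methylene lactone (a Michael acceptor, unveiled last), two acetates beside two lactones (no hydride reagents, no strong nucleophiles) and two tetrasubstituted alkenes (no electrophilic oxidants).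

The difficulty is three face problems:
- Oxygen at C2 sits on the face that neither a cycloaddition of a C2-oxygenated cyclopentadiene (oxygen steers the dienophile to its own face) nor hydride reduction of a C2 ketone would deliver.
- The dienophile face needed at C11' is the one that the cis-fused lower lactone screens with its own ring carbon C6'.
- C10 must be set on a flexible ring.

The plan rests on one feature: in the seven-membered ring the C9–C10 bond lies between the lactone carbinol C8 and the quaternary bridgehead C1. A vinyl group on C8 and an isopropenyl group on C1 of a preformed norbornene can therefore be joined, leaving only C10 to a hydrogenation.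

## Retrosynthetic reasoning

**C11=C13 and the C6' silyl ether (36 ⇐ 35 ⇐ 33 ⇐ 32).** The exocyclic methylene is cut first, because it would not survive metathesis, hydrogenation or peroxide. Forward, C13 is added to the lactone enolate of 32 as an aminomethyl group (33) and unveiled by elimination (35). The only protecting group is then removed.

**C9–H and C10–H (32 ⇐ 31 ⇐ 30).** C10 is traced back to the trisubstituted alkene of 30. The hydrogenation must add to the face of C9=C10 that carries O8 and C13'; the other face is covered by the acetoxy-bearing bridge. The free C6' hydroxyl is silylated first (31) so that it cannot direct the catalyst to the neighbouring C5'=C10' alkene.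

**C9=C10 (30 ⇐ 29), the key disconnection.** Cutting this alkene removes the seven-membered ring and no stereocentre. What remains, 29, is a norbornene with an isopropenyl group on C1 and a trans vinyl lactone on the C5 side chain. The cut is placed here because both ends sit on adjacent atoms of a rigid bicycle, and because it lets the two halves be joined before any medium ring exists.

**Position of the lower lactone (29 ⇐ 27).** In 29 the lower lactone is closed to O8' as in the target. It is traced back to the isomer 27 with the lactone on O6' and a silyl ether on O8'. Only in this trans-fused isomer is the face of C11' that must bond the open one. Forward, desilylation and acyl migration return the lactone to its natural position.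

**C2–O and the isopropenyl group (27 ⇐ 26 ⇐ 25 ⇐ 24 ⇐ 23).** The C2 acetate is traced to a C2–Si bond (oxidation with retention) and the isopropenyl group to a methyl ketone. Both are tied together in 23 as one oxasilole ring: a silyl enol ether of the ketone whose silicon sits on C2. The ketone is methylenated before the oxidation, so that no β-hydroxy ketone prone to retro-aldol opening of the strained bicycle is made.

**C1–C13' and C3–C11' (23 ⇐ 22 + 3).** Both bonds to the lower half are cut at once, giving the silicon-bridged cyclopentadiene 22 and the methylene lactone 3. Silicon is used at C2 because a dienophile adds anti to it, which puts it, and later oxygen, over C4=C5. The bridge to the C1 substituent holds silicon on C2, since a shift to C3 would need a double bond at a bridgehead of a small bicycle.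

**Si–C2, Si–O and C1–C10 (22 ⇐ 20 ⇐ 17 + 18 ⇐ 16).** The bridge is cut back to the acetyl cyclopentadiene 20, which is as acidic as a 1,3-diketone. The acetyl group is placed regiospecifically on C1 by coupling the dienyl triflate 17 (from enone 16) with the acyl anion equivalent 18.

**C5–C6 (16 ⇐ 12 + 14 ⇐ 13).** The side chain is attached by sp3–sp2 coupling of the iodide 12 with the α-iodoenone 14, made from 13. An organozinc tolerates the lactone.

**C7–C8 (12 ⇐ 11 ⇐ 10 ⇐ 9 ⇐ 6 + 7; 6 ⇐ 4 + 5).** The trans vinyl lactone comes from a syn-aldol of the succinate imide 6 with 7: the syn adduct lactonises to the trans lactone. The auxiliary 4 sets both centres absolutely, and the acyl carbon becomes C6.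

**Lower half (3 ⇐ 1).** 3 is the 6',12'-lactone isomer of natural 1, trapped as its C8' silyl ether. All four lower stereocentres are taken over unchanged.

## Alternatives that were turned down

**Alternative 1:** The lower cyclohexene is opened at C6'–C5' and C9'–C10'. Forward, a zerovalent nickel carbene catalyst (Ni(cod)2 with an N-aryl imidazolylidene) would insert an internal alkyne into the C6'–C9' bond of a cyclobutanone fused to the lower lactone, giving the cyclohexenone A1 with the tetrasubstituted alkene and the side chain in one operation.
- For: it makes the most substituted alkene and a ring at once. Because the lower carbocycle is absent while the spiro centre is made, C6' cannot screen C11'. On this point it is stronger than the chosen route, which has to move the lactone to O6' and back.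
- Against: four stereocentres that 1 supplies for nothing must be built. The insertion must tell apart the two ends of an unsymmetrical dialkyl alkyne. The acyl–nickel intermediate sits next to the epimerisable C7'. A1 still needs a reduction at C6' that brings hydride from the lactone side.
- Comparison: clearly longer. The chosen strategy keeps 1 intact and spends its risk on one ring closure.

**Alternative 2:** The norbornene is opened at C2–C3. Forward, Me2AlCl would activate an aldehyde carbon (C2) on C1 for a transannular carbonyl-ene reaction with a C3=C4 alkene. C2–C3 forms, hydrogen passes from C5 to oxygen, C4=C5 appears, and A2 results with its hydroxyl over the new alkene.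
- For: the ene geometry puts oxygen on exactly the face that is hardest to reach. For C2 this is stronger than the silicon sequence used here, which costs four operations after the cycloaddition.
- Against: the step only closes a bridge. The two halves must already be joined through C1–C13' and C3–C11' in a cyclohexene carrying the quaternary C1 and the spiro C11', and no equally convergent reaction exists for that. The seven-membered ring and C10 must be in place beforehand. A strained bicycle has to be closed against Prins-type pathways.
- Comparison: the chosen strategy joins the halves in one cycloaddition and builds the seven-membered ring late on a rigid template.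

**Alternative 3:** The saturated bridge is opened at C13'–C11'. Forward, SmI2 would cleave an α-phenylsulfonyl group on the lower lactone to a samarium enolate at C11' that adds to a formyl group (C13') on C1, closing the five-membered ring and giving A3.
- For: mild generation of a fully substituted enolate. Chelation of samarium between aldehyde and lactone can order the transition state, a control at C11' at least as strong as the exo rule of a cycloaddition. The new carbon enters C11' from the open H-7' face of the cis-fused lactone.
- Against: A3 carries a hydroxyl at C13' that the target lacks; removing it from a position between two quaternary carbons, with an α-methylene lactone present, costs two to three steps of doubtful chemoselectivity. SmI2 also reduces α-methylene lactones. The C3–C11' bond must first be made by an intermolecular alkylation of two hindered partners.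
- Comparison: the chosen route forms both bonds in one step and leaves nothing to delete.

Key step: step 18

Remark: 1 is taken in the configuration drawn, and its cis-fused 8',12'-lactone is assumed to be the thermodynamically preferred lactone isomer, as its isolation in this form suggests. 22 is drawn as its C2-sp3 tautomer, which equilibrates with its 1,5-hydrogen-shift isomers and its C2 epimer.

## Steps

Step 1
Reactants: 1 1-O-acetylbritannilactone
Product: 3 6',12'-lactone isomer of 1 as its C8' tert-butyldimethylsilyl ether, via 6',12'-lactone alcohol 2 (not isolated)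
Conditions: DBU (0.3 equiv), TBSCl, imidazole, DMF, 40 °C
Reagents that add atoms: tert-butyl(chloro)dimethylsilane, CC(C)(C)[Si](C)(C)Cl
Why: Base-mediated acyl migration equilibrates the cis-fused 8',12'-lactone with its trans-fused 6',12' isomer 2; only 2 has an unhindered secondary hydroxyl (C8'), so the bulky silyl chloride drains it from the equilibrium (silyl ether formation under Curtin–Hammett conditions). In the trans-fused lactone the ring carbon next to the methylene (C8') lies on the face opposite to the one that has to bond in step 12.

Step 2
Reactants: 4 (4R)-4-benzyl-1,3-oxazolidin-2-one; 5 methyl 4-chloro-4-oxobutanoate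
Product: 6 methyl 4-[(4R)-4-benzyl-2-oxo-1,3-oxazolidin-3-yl]-4-oxobutanoate
Conditions: n-BuLi, THF, −78 °C; then 5, −78 → 0 °C
Reagents that add atoms: none
Why: N-Acylation of the lithiated oxazolidinone by the acid chloride; the methyl ester is not attacked at low temperature.

Step 3
Reactants: 6 methyl 4-[(4R)-4-benzyl-2-oxo-1,3-oxazolidin-3-yl]-4-oxobutanoate; 7 acrolein
Product: 9 (4R)-4-benzyl-3-{[(2S,3R)-2-ethenyl-5-oxooxolan-3-yl]carbonyl}-1,3-oxazolidin-2-one, via syn-aldol adduct 8 (not isolated)
Conditions: Bu2BOTf, iPr2NEt, CH2Cl2, −78 → 0 °C; 7, −78 → 0 °C; H2O2, MeOH, pH 7 buffer; then PPTS, toluene, 60 °C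
Reagents that add atoms: none
Why: Evans syn-aldol reaction: the dibutylboron Z-enolate of the imide (the imide α-CH2 is enolised, not the ester) adds to acrolein through the chair transition state ruled by the (R)-benzyl auxiliary and sets C7 (R) and C8 (S). The syn adduct closes onto the methyl ester to the γ-lactone, in which the acyl and vinyl groups are trans.

Step 4
Reactants: 9 (4R)-4-benzyl-3-{[(2S,3R)-2-ethenyl-5-oxooxolan-3-yl]carbonyl}-1,3-oxazolidin-2-one
Product: 10 (2S,3R)-2-ethenyl-5-oxooxolane-3-carboxylic acid
Conditions: LiOH, H2O2, THF/H2O, 0 °C; Na2SO3; then 1 M HCl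
Reagents that add atoms: hydrogen peroxide, OO
Why: Hydroperoxide cleaves the exocyclic imide carbonyl and returns the auxiliary; any lactone that opens closes again on acidification, since only the γ-lactone to O8 can form.

Step 5
Reactants: 10 (2S,3R)-2-ethenyl-5-oxooxolane-3-carboxylic acid
Product: 11 (4S,5S)-5-ethenyl-4-(hydroxymethyl)oxolan-2-one
Conditions: i-BuOCOCl, N-methylmorpholine, THF, −15 °C; then NaBH4, H2O, −15 → 0 °C
Reagents that add atoms: none
Why: Reduction of the mixed carbonic anhydride by borohydride reduces the acid in the presence of the lactone and of the vinyl group, which rules out borane.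

Step 6
Reactants: 11 (4S,5S)-5-ethenyl-4-(hydroxymethyl)oxolan-2-one
Product: 12 (4R,5S)-5-ethenyl-4-(iodomethyl)oxolan-2-one
Conditions: I2, PPh3, imidazole, CH2Cl2, 0 °C → rt
Reagents that add atoms: iodine, II
Why: Appel-type iodination of the primary alcohol under near-neutral conditions, which gives the alcohol no chance to translactonise.

Step 7
Reactants: 13 3-methylcyclopent-2-en-1-one
Product: 14 2-iodo-3-methylcyclopent-2-en-1-one
Conditions: I2, pyridine, CH2Cl2, rt
Reagents that add atoms: iodine, II
Why: α-Iodination of the enone by conjugate addition of pyridine, iodination of the enolate and elimination.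

Step 8
Reactants: 12 (4R,5S)-5-ethenyl-4-(iodomethyl)oxolan-2-one; 14 2-iodo-3-methylcyclopent-2-en-1-one
Product: 16 2-{[(2S,3R)-2-ethenyl-5-oxooxolan-3-yl]methyl}-3-methylcyclopent-2-en-1-one, via alkylzinc iodide 15 (not isolated)
Conditions: Zn dust (activated with BrCH2CH2Br and Me3SiCl), LiCl, THF, 40 °C; then 14, Pd2(dba)3 (2.5 mol %), SPhos (10 mol %), THF, rt → 45 °C
Reagents that add atoms: none
Why: Negishi coupling: zinc inserts into the primary C–I bond without touching the lactone, and the alkylzinc iodide couples with the α-iodoenone at zerovalent palladium to make C5–C6. No stereocentre takes part.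

Step 9
Reactants: 16 2-{[(2S,3R)-2-ethenyl-5-oxooxolan-3-yl]methyl}-3-methylcyclopent-2-en-1-one
Product: 17 2-{[(2S,3R)-2-ethenyl-5-oxooxolan-3-yl]methyl}-3-methylcyclopenta-1,3-dien-1-yl trifluoromethanesulfonate
Conditions: Tf2O, 2,6-di-tert-butyl-4-methylpyridine, CH2Cl2, −78 → 0 °C
Reagents that add atoms: trifluoromethanesulfonic anhydride, O=S(=O)(OS(=O)(=O)C(F)(F)F)C(F)(F)F
Why: O-Triflation of the enone carbonyl and loss of a ring proton give the dienyl triflate (enol triflate formation); no enolate base is used, so the lactone is untouched.

Step 10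
Reactants: 17 2-{[(2S,3R)-2-ethenyl-5-oxooxolan-3-yl]methyl}-3-methylcyclopenta-1,3-dien-1-yl trifluoromethanesulfonate; 18 tributyl(1-ethoxyethenyl)stannane
Product: 20 1-(2-{[(2S,3R)-2-ethenyl-5-oxooxolan-3-yl]methyl}-3-methylcyclopenta-1,3-dien-1-yl)ethan-1-one, via ethoxyvinyl diene 19 (not isolated)
Conditions: Pd(PPh3)4 (5 mol %), LiCl, THF, 60 °C; then 1 M HCl, THF, rt
Reagents that add atoms: water, O
Why: Stille coupling of the dienyl triflate with the acyl anion equivalent, then hydrolysis of the enol ether to the methyl ketone. This fixes the acetyl group on C1, which no electrophilic substitution of the cyclopentadienide could do regioselectively.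

Step 11
Reactants: 20 1-(2-{[(2S,3R)-2-ethenyl-5-oxooxolan-3-yl]methyl}-3-methylcyclopenta-1,3-dien-1-yl)ethan-1-one
Product: 22 4-{[(2S,3R)-2-ethenyl-5-oxooxolan-3-yl]methyl}-5-methyl-3-methylidene-1,1-di(propan-2-yl)-3,6a-dihydro-1H-cyclopenta[c][1,2]oxasilole (silicon on C2 and oxygen on C10 of the guaiane numbering; both C2 epimers), via chlorosilyloxy fulvene 21 (not isolated)
Conditions: KHMDS (1.0 equiv), THF, −78 °C; iPr2SiCl2 (1.0 equiv), −78 → 0 °C; KHMDS (1.0 equiv), −78 → 0 °C
Reagents that add atoms: dichlorodi(propan-2-yl)silane, CC(C)[Si](Cl)(Cl)C(C)C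
Why: The acetyl cyclopentadiene is deprotonated like a 1,3-diketone and its fulvenolate is silylated on oxygen; the 6-methyl group of the resulting siloxyfulvene is then deprotonated to a cyclopentadienide, which attacks the remaining Si–Cl bond through C2, the only unsubstituted neighbour of C1 (cyclopentadienide silylation, five-membered ring). The oxasilole ring keeps silicon on C2, because a shift to C3 would need a bridgehead double bond.

Step 12
Reactants: 22 silicon-bridged cyclopentadiene; 3 6',12'-lactone isomer of 1 as its C8' silyl ether
Product: 23 cycloadduct: norbornene with C1–C13' and C3–C11' bonds, spiro lactone at C11' with C12' exo, oxasilole ring bridging C1 (through C10 and oxygen) and C2 (silicon, over C4=C5)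
Conditions: toluene, BHT (cat.), 90 °C, sealed tube
Reagents that add atoms: none
Why: Diels–Alder reaction: the unsubstituted terminus C3 takes the quaternary carbon C11' and the substituted terminus C1 takes C13' (steric regiocontrol), the dienophile comes in anti to silicon so that silicon ends on the bridge over C4=C5, and the s-cis-locked methylene lactone reacts exo, with C12' toward the C2 bridge that shows only hydrogen on that side. On the trans-fused lactone of 3 the open face is that of H-7' (C8' and its silyloxy group screen the other), and this sense of addition places C3 on the C6' side once the lactone is back on O8'. The two C2 epimers of 22 interconvert through 1,5-hydrogen shifts at this temperature, so the epimer matched to 3 is the one consumed.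

Step 13
Reactants: 23 cycloadduct
Product: 24 methyl ketone on C1 and hydroxydi(propan-2-yl)silyl group on C2
Conditions: 0.1 M HCl, THF/H2O, 0 °C
Reagents that add atoms: water, O
Why: Hydrolysis of the silyl enol ether: protonation at the methylene carbon and attack of water at silicon give the methyl ketone and the silanol; the C–Si bond and the C8' silyl ether survive cold dilute acid.

Step 14
Reactants: 24 ketone silanol
Product: 25 isopropenyl group on C1 and hydroxydi(propan-2-yl)silyl group on C2
Conditions: Zn, CH2Br2, TiCl4, THF/CH2Cl2, 0 °C → rt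
Reagents that add atoms: dibromomethane, BrCBr
Why: Takai–Lombardo methylenation: the non-basic zinc–titanium methylene reagent converts hindered ketones into 1,1-disubstituted alkenes and leaves lactones and the acetate alone. Doing it before the oxidation avoids a β-hydroxy ketone that could open the strained bicycle by retro-aldol cleavage.

Step 15
Reactants: 25 isopropenyl silanol
Product: 26 secondary alcohol at C2 (hydroxyl over C4=C5)
Conditions: KF, KHCO3, 30% H2O2, THF/MeOH, 40 °C
Reagents that add atoms: hydrogen peroxide, OO
Why: Tamao oxidation: fluoride and hydroperoxide add to silicon and C2 migrates from silicon to oxygen with retention, so the hydroxyl takes the place of silicon over C4=C5. Nucleophilic peroxide does not touch the unactivated alkenes.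

Step 16
Reactants: 26 C2 alcohol
Product: 27 C2 acetate (lower lactone still on O6', silyl ether on O8')
Conditions: Ac2O, DMAP, pyridine, CH2Cl2, rt
Reagents that add atoms: acetic anhydride, CC(=O)OC(C)=O
Why: DMAP-catalysed acetylation of the hindered secondary alcohol.

Step 17
Reactants: 27 C2 acetate with 6',12'-lactone
Product: 29 norbornene with isopropenyl group on C1, trans vinyl lactone arm on C5, C2 acetate, lower lactone on O8' and free C6' hydroxyl, via 8'-hydroxy 6',12'-lactone 28 (not isolated)
Conditions: HF·pyridine, THF, 0 °C → rt; then DBU (0.2 equiv), CH2Cl2, rt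
Reagents that add atoms: none
Why: Fluoride removes the C8' silyl ether, and base-catalysed acyl migration moves the lactone carbonyl from O6' to O8' (translactonisation), back to the cis-fused arrangement in which 1 itself rests. No bond to a stereocentre is broken, so C6', C7', C8' and C11' keep their configuration.

Step 18
Reactants: 29 ring-closing metathesis precursor
Product: 30 9,10-dehydro target lacking the upper methylene (seven-membered ring closed, C9=C10)
Conditions: second-generation Grubbs catalyst (H2IMes)(PCy3)Cl2Ru=CHPh (10 mol %), 1,4-benzoquinone (20 mol %), toluene (2 mM), 80 °C, argon purge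
Reagents that add atoms: none
Why: The ruthenium benzylidene exchanges onto the monosubstituted vinyl group on C8; the new alkylidene adds across the isopropenyl group on C1 to a ruthenacyclobutane, and cycloreversion gives the trisubstituted C9=C10 alkene and a ruthenium methylidene, while the two terminal methylene groups leave as ethene. The closest known reaction type is ring-closing metathesis to trisubstituted cycloheptenes next to a quaternary carbon with second-generation catalysts. The ring that closes is the seven-membered ring C1–C10–C9–C8–C7–C6–C5, and it closes on a template: C1 and C5 are neighbours in the rigid norbornene, so their substituents are held cis and within reach, and the trans lactone points the vinyl group toward C10. No stereocentre is formed, and C1 and C8 are not touched. The step needs chemoselectivity among four alkenes: the two tetrasubstituted ones are inert to the catalyst, and initiation at the least hindered vinyl group decides the direction of ring closure. The competing reactions are intermolecular metathesis of the vinyl groups, countered by high dilution and removal of ethene, and double-bond migration by ruthenium hydrides, countered by benzoquinone. The free C6' hydroxyl, the acetates and the lactones are tolerated by the catalyst.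

Step 19
Reactants: 30 9,10-dehydro compound with free C6' hydroxyl
Product: 31 C6' triethylsilyl ether of 30
Conditions: Et3SiOTf, 2,6-lutidine, CH2Cl2, −78 → 0 °C
Reagents that add atoms: triethylsilyl trifluoromethanesulfonate, CC[Si](CC)(CC)OS(=O)(=O)C(F)(F)F
Why: Silyl ether formation; it keeps the allylic hydroxyl from directing the iridium catalyst to C5'=C10' in step 20 and from consuming base in step 21.

Step 20
Reactants: 31 C6' triethylsilyl ether
Product: 32 9,10-dihydro compound with the C10 methyl on the face of the C2 bridge
Conditions: [Ir(cod)(PCy3)(py)]PF6 (5 mol %), H2 (1 atm), CH2Cl2, 0 °C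
Reagents that add atoms: none
Why: Homogeneous hydrogenation of the trisubstituted alkene, which is reduced much faster than the two tetrasubstituted ones. Hydrogen is delivered to the face of C9=C10 that carries the lactone oxygen on C8 and C13', since the other face lies under the acetoxy-bearing bridge; this puts hydrogen on C10 cis to C13' and the methyl group on the side of C2.

Step 21
Reactants: 32 9,10-dihydro compound
Product: 33 α-(dimethylaminomethyl) lactone (C11 epimers)
Conditions: LiHMDS (1.1 equiv), THF, −78 °C; then CH2=NMe2 I, −78 → 0 °C
Reagents that add atoms: N,N-dimethylmethyleneiminium iodide (Eschenmoser's salt), C[N+](C)=C.[I-]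
Why: The lactone α-CH2 (C11) is several pKa units more acidic than the acetate methyl groups, so one equivalent of the hindered amide gives the lactone enolate, which is aminomethylated (Mannich reaction). The spiro lactone has no α-hydrogen.

Step 22
Reactants: 33 α-(dimethylaminomethyl) lactone
Product: 35 α-methylene lactone with C6' triethylsilyl ether, via trimethylammonium iodide 34 (not isolated)
Conditions: MeI, CH2Cl2, rt; then aq. NaHCO3, EtOAc, rt
Reagents that add atoms: none
Why: Quaternisation and Hofmann-type elimination through the only acidic hydrogen (on C11) give the exocyclic methylene; bicarbonate leaves the acetates alone.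

Step 23
Reactants: 35 silyl-protected target
Product: 36 CNP0211028.3
Conditions: HF·pyridine, pyridine, THF, 0 °C → rt
Reagents that add atoms: none
Why: Buffered fluoride removes the triethylsilyl ether without a base that could add to the methylene lactone or shift the lower lactone to O6'.

## Compound list

1 | 1-O-acetylbritannilactone | C=C1C(=O)O[C@@H]2CC(C)=C([C@@H](C)CCCOC(C)=O)[C@@H](O)[C@@H]21 | starting material
2 | 6',12'-lactone isomer of 1 (lactone on O6', trans-fused; free C8' hydroxyl) | C=C1C(=O)O[C@@H]2C([C@@H](C)CCCOC(C)=O)=C(C)C[C@@H](O)[C@@H]12 | intermediate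
3 | C8' tert-butyldimethylsilyl ether of 2 | C=C1C(=O)O[C@@H]2C([C@@H](C)CCCOC(C)=O)=C(C)C[C@@H](O[Si](C)(C)C(C)(C)C)[C@@H]12 | intermediate
4 | (4R)-4-benzyl-1,3-oxazolidin-2-one | O=C1N[C@H](Cc2ccccc2)CO1 | starting material
5 | methyl 4-chloro-4-oxobutanoate | COC(=O)CCC(Cl)=O | starting material
6 | methyl 4-[(4R)-4-benzyl-2-oxo-1,3-oxazolidin-3-yl]-4-oxobutanoate | COC(=O)CCC(=O)N1C(=O)OC[C@H]1Cc1ccccc1 | intermediate
7 | acrolein (prop-2-enal) | C=CC=O | starting material
8 | methyl (3R,4S)-3-[(4R)-4-benzyl-2-oxo-1,3-oxazolidine-3-carbonyl]-4-hydroxyhex-5-enoate | COC(=O)C[C@H]([C@@H](O)C=C)C(=O)N1C(=O)OC[C@H]1Cc1ccccc1 | intermediate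
9 | (4R)-4-benzyl-3-{[(2S,3R)-2-ethenyl-5-oxooxolan-3-yl]carbonyl}-1,3-oxazolidin-2-one | C=C[C@@H]1OC(=O)C[C@H]1C(=O)N2C(=O)OC[C@H]2Cc3ccccc3 | intermediate
10 | (2S,3R)-2-ethenyl-5-oxooxolane-3-carboxylic acid | C=C[C@@H]1OC(=O)C[C@H]1C(=O)O | intermediate
11 | (4S,5S)-5-ethenyl-4-(hydroxymethyl)oxolan-2-one | C=C[C@@H]1OC(=O)C[C@H]1CO | intermediate
12 | (4R,5S)-5-ethenyl-4-(iodomethyl)oxolan-2-one | C=C[C@@H]1OC(=O)C[C@H]1CI | intermediate
13 | 3-methylcyclopent-2-en-1-one | CC1=CC(=O)CC1 | starting material
14 | 2-iodo-3-methylcyclopent-2-en-1-one | CC1=C(I)C(=O)CC1 | intermediate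
15 | {[(2S,3R)-2-ethenyl-5-oxooxolan-3-yl]methyl}zinc iodide | C=C[C@@H]1OC(=O)C[C@H]1C[Zn]I | intermediate
16 | 2-{[(2S,3R)-2-ethenyl-5-oxooxolan-3-yl]methyl}-3-methylcyclopent-2-en-1-one | C=C[C@@H]1OC(=O)C[C@H]1CC2=C(C)CCC2=O | intermediate
17 | 2-{[(2S,3R)-2-ethenyl-5-oxooxolan-3-yl]methyl}-3-methylcyclopenta-1,3-dien-1-yl trifluoromethanesulfonate | C=C[C@@H]1OC(=O)C[C@H]1CC2=C(OS(=O)(=O)C(F)(F)F)CC=C2C | intermediate
18 | tributyl(1-ethoxyethenyl)stannane | CCCC[Sn](CCCC)(CCCC)C(=C)OCC | starting material
19 | 1-(1-ethoxyethenyl) analogue of 20 (enol ether on C1 of the diene) | C=C[C@@H]1OC(=O)C[C@H]1CC2=C(C(=C)OCC)CC=C2C | intermediate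
20 | 1-(2-{[(2S,3R)-2-ethenyl-5-oxooxolan-3-yl]methyl}-3-methylcyclopenta-1,3-dien-1-yl)ethan-1-one | C=C[C@@H]1OC(=O)C[C@H]1CC2=C(C(C)=O)CC=C2C | intermediate
21 | 6-methyl-6-{[chlorodi(propan-2-yl)silyl]oxy}fulvene carrying the lactone arm on C1 and methyl on C2 of the fulvene ring | C=C[C@@H]1OC(=O)C[C@H]1CC2=C(C)C=CC2=C(C)O[Si](Cl)(C(C)C)C(C)C | intermediate
22 | 4-{[(2S,3R)-2-ethenyl-5-oxooxolan-3-yl]methyl}-5-methyl-3-methylidene-1,1-di(propan-2-yl)-3,6a-dihydro-1H-cyclopenta[c][1,2]oxasilole | C=C[C@@H]1OC(=O)C[C@H]1CC2=C3C(=C)O[Si](C(C)C)(C(C)C)C3C=C2C | intermediate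
23 | cycloadduct: norbornene with oxasilole ring across C1/C2 (Si on C2 over C4=C5), spiro 6',12'-lactone at C11' (C12' exo), C8' OTBS | C=C[C@@H]1OC(=O)C[C@H]1CC3=C(C)[C@@H]4[C@@]5(C(=O)O[C@@H]6C([C@@H](C)CCCOC(C)=O)=C(C)C[C@@H](O[Si](C)(C)C(C)(C)C)[C@H]65)C[C@@]3(C(=C)O[Si]7(C(C)C)C(C)C)[C@@H]47 | intermediate
24 | as 23, with acetyl on C1 and hydroxydi(propan-2-yl)silyl on C2 | C=C[C@@H]1OC(=O)C[C@H]1CC3=C(C)[C@@H]4[C@@]5(C(=O)O[C@@H]6C([C@@H](C)CCCOC(C)=O)=C(C)C[C@@H](O[Si](C)(C)C(C)(C)C)[C@H]65)C[C@@]3(C(C)=O)[C@@H]4[Si](O)(C(C)C)C(C)C | intermediate
25 | as 24, with isopropenyl on C1 | C=C[C@@H]1OC(=O)C[C@H]1CC3=C(C)[C@@H]4[C@@]5(C(=O)O[C@@H]6C([C@@H](C)CCCOC(C)=O)=C(C)C[C@@H](O[Si](C)(C)C(C)(C)C)[C@H]65)C[C@@]3(C(C)=C)[C@@H]4[Si](O)(C(C)C)C(C)C | intermediate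
26 | as 25, with hydroxyl on C2 (over C4=C5) | C=C[C@@H]1OC(=O)C[C@H]1CC3=C(C)[C@@H]4[C@@]5(C(=O)O[C@@H]6C([C@@H](C)CCCOC(C)=O)=C(C)C[C@@H](O[Si](C)(C)C(C)(C)C)[C@H]65)C[C@@]3(C(C)=C)[C@@H]4O | intermediate
27 | C2 acetate of 26 | C=C[C@@H]1OC(=O)C[C@H]1CC3=C(C)[C@@H]4[C@@]5(C(=O)O[C@@H]6C([C@@H](C)CCCOC(C)=O)=C(C)C[C@@H](O[Si](C)(C)C(C)(C)C)[C@H]65)C[C@@]3(C(C)=C)[C@@H]4OC(C)=O | intermediate
28 | as 27, with free C8' hydroxyl (lactone still on O6') | C=C[C@@H]1OC(=O)C[C@H]1CC3=C(C)[C@@H]4[C@@]5(C(=O)O[C@@H]6C([C@@H](C)CCCOC(C)=O)=C(C)C[C@@H](O)[C@H]65)C[C@@]3(C(C)=C)[C@@H]4OC(C)=O | intermediate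
29 | ring-closing metathesis precursor: norbornene with isopropenyl on C1, trans vinyl lactone arm on C5, C2 acetate, lower 8',12'-lactone, free C6' hydroxyl | C=C[C@@H]1OC(=O)C[C@H]1CC3=C(C)[C@@H]4[C@@]5(C(=O)O[C@@H]6CC(C)=C([C@@H](C)CCCOC(C)=O)[C@@H](O)[C@@H]65)C[C@@]3(C(C)=C)[C@@H]4OC(C)=O | intermediate
30 | 9,10-dehydro target lacking the upper methylene | C1C(=O)O[C@H]2C=C(C)[C@@]34C[C@]5(C(=O)O[C@@H]6CC(C)=C([C@@H](C)CCCOC(C)=O)[C@@H](O)[C@@H]65)[C@@H](C(C)=C3C[C@H]12)[C@H]4OC(C)=O | intermediate
31 | C6' triethylsilyl ether of 30 | C1C(=O)O[C@H]2C=C(C)[C@@]34C[C@]5(C(=O)O[C@@H]6CC(C)=C([C@@H](C)CCCOC(C)=O)[C@@H](O[Si](CC)(CC)CC)[C@@H]65)[C@@H](C(C)=C3C[C@H]12)[C@H]4OC(C)=O | intermediate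
32 | 9,10-dihydro compound (C10 methyl on the face of C2), C6' OTES, no upper methylene | C1C(=O)O[C@H]2C[C@H](C)[C@@]34C[C@]5(C(=O)O[C@@H]6CC(C)=C([C@@H](C)CCCOC(C)=O)[C@@H](O[Si](CC)(CC)CC)[C@@H]65)[C@@H](C(C)=C3C[C@H]12)[C@H]4OC(C)=O | intermediate
33 | 11-(dimethylaminomethyl) derivative of 32 (C11 epimers) | CN(C)CC1C(=O)O[C@H]2C[C@H](C)[C@@]34C[C@]5(C(=O)O[C@@H]6CC(C)=C([C@@H](C)CCCOC(C)=O)[C@@H](O[Si](CC)(CC)CC)[C@@H]65)[C@@H](C(C)=C3C[C@H]12)[C@H]4OC(C)=O | intermediate
34 | trimethylammonium iodide of 33 | C[N+](C)(C)CC1C(=O)O[C@H]2C[C@H](C)[C@@]34C[C@]5(C(=O)O[C@@H]6CC(C)=C([C@@H](C)CCCOC(C)=O)[C@@H](O[Si](CC)(CC)CC)[C@@H]65)[C@@H](C(C)=C3C[C@H]12)[C@H]4OC(C)=O.[I-] | intermediate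
35 | C6' triethylsilyl ether of the target | C=C1C(=O)O[C@H]2C[C@H](C)[C@@]34C[C@]5(C(=O)O[C@@H]6CC(C)=C([C@@H](C)CCCOC(C)=O)[C@@H](O[Si](CC)(CC)CC)[C@@H]65)[C@@H](C(C)=C3C[C@H]12)[C@H]4OC(C)=O | intermediate
36 | CNP0211028.3 | C=C1C(=O)O[C@H]2C[C@H](C)[C@@]34C[C@]5(C(=O)O[C@@H]6CC(C)=C([C@@H](C)CCCOC(C)=O)[C@@H](O)[C@@H]65)[C@@H](C(C)=C3C[C@H]12)[C@H]4OC(C)=O | target

## Step count and least certain steps

Total: 23 steps. Longest linear sequence: 21 steps (steps 2–6 and 8–23).

**Step 18 (key step).** The ruthenium alkylidene formed at the C8 vinyl group may fail to add to the isopropenyl group, which is 1,1-disubstituted and sits on a quaternary carbon. Intermolecular metathesis of the vinyl groups and hydride-induced double-bond migration would then take over. Fallback, from 29 back to the route at 30: the two terminal alkenes are cleaved by Lemieux–Johnson oxidation (OsO4 cat., NaIO4, 2,6-lutidine, dioxane/H2O; the tetrasubstituted alkenes react much more slowly) to the keto aldehyde F1, with a methyl ketone at C10 and an aldehyde at C9. The ring is then closed by intramolecular McMurry coupling with low-valent titanium (TiCl3(DME)1.5, Zn–Cu, DME, reflux, slow addition), which gives the same C9=C10 alkene.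

**Step 12.** The cycloaddition may go through the wrong diene: the exocyclic enol ether and C1=C5 of 22 form a second, s-cis-locked, electron-rich diene, and two hindered partners need heat, at which the diene can also decompose. Fallback, from 22 back at 24: methanol is added across the enol ether (MeOH, PPTS cat., CH2Cl2, 0 °C) to give the mixed silyl methyl ketal F2, which has only the cyclopentadiene left. Its cycloaddition with 3 would give the ketal adduct F3, and the dilute acid of step 13 would convert F3 into 24.

**Step 11.** The C2–Si bond may fail to close: the amide base can attack silicon or the lactone instead of the fulvene methyl group, or the cyclopentadienide can be silylated intermolecularly. Fallback with known chemistry, from 16 back at 26: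
- 2-propenylmagnesium bromide with CeCl3 adds to the ketone of 16 to give the isopropenyl carbinol F4.
- Dehydration with the Burgess reagent gives the isopropenyl cyclopentadiene F5.
- Deprotonation (KHMDS) and silylation with chloro(isopropoxy)dimethylsilane give the unbridged 5-silyl diene F6.
- Cycloaddition with 3 gives the adduct F7, which is oxidised under the conditions of step 15 to 26.

Without the bridge, silicon can migrate to C3 and the isopropenyl group offers a second diene, so regioisomeric adducts would have to be separated. That is why this is the fallback and not the route.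

**Step 17.** The acyl migration may stop short: the position of the equilibrium between the trans-fused lactone 28 and the cis-fused lactone 29 is not known for the adduct, where C6' comes close to C4 and its methyl group. Fallback, from 27 back at 29: instead of one thermodynamic relaxation, the mixture is resolved by chromatography and recovered 28 is re-equilibrated under acid catalysis (camphorsulfonic acid, toluene, 50 °C) and recycled. This makes no new compound (F0).

**Step 1.** Silylation may outrun acyl migration, so that the hindered C6' hydroxyl of 1 is silylated and the dynamic resolution is lost; the base may also move the exocyclic double bond into the lactone ring. Fallback, from 1 back at 3: the two events are separated. 1 is equilibrated with camphorsulfonic acid in toluene, 2 is isolated with recycling of 1, and isolated 2 is silylated with TBSCl and imidazole. This makes no new compound (F0).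

**Step 20.** Facial selectivity may be poor, because the acetate carbonyl on C2 can bind iridium and deliver hydrogen to the wrong face; the strained tetrasubstituted C4=C5 alkene may also be over-reduced. Fallback, from 31 back at 32: substrate direction is given up for catalyst control with a chiral iridium phosphine–oxazoline complex, [Ir(cod)(L)][B(C6H3(CF3)2)4] with L = (S)- or (R)-4-tert-butyl-2-[2-(diphenylphosphanyl)phenyl]-4,5-dihydrooxazole. It reduces unfunctionalised trisubstituted alkenes with the facial sense set by the ligand enantiomer. This makes no new compound (F0).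

## Further compounds

F1 | step 18 | keto aldehyde: as 29, with formyl in place of vinyl on C8 and acetyl in place of isopropenyl on C1 | O=C[C@@H]1OC(=O)C[C@H]1CC3=C(C)[C@@H]4[C@@]5(C(=O)O[C@@H]6CC(C)=C([C@@H](C)CCCOC(C)=O)[C@@H](O)[C@@H]65)C[C@@]3(C(C)=O)[C@@H]4OC(C)=O
F2 | step 12 | mixed silyl methyl ketal of 22 (methanol added across the exocyclic enol ether; C10 epimers) | C=C[C@@H]1OC(=O)C[C@H]1CC2=C3C(C)(OC)O[Si](C(C)C)(C(C)C)C3C=C2C
F3 | step 12 | cycloadduct of F2 with 3 (as 23, with C10 as methyl ketal carbon) | C=C[C@@H]1OC(=O)C[C@H]1CC3=C(C)[C@@H]4[C@@]5(C(=O)O[C@@H]6C([C@@H](C)CCCOC(C)=O)=C(C)C[C@@H](O[Si](C)(C)C(C)(C)C)[C@H]65)C[C@@]3(C(C)(OC)O[Si]7(C(C)C)C(C)C)[C@@H]47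
F4 | step 11 | 2-{[(2S,3R)-2-ethenyl-5-oxooxolan-3-yl]methyl}-3-methyl-1-(prop-1-en-2-yl)cyclopent-2-en-1-ol | C=C[C@@H]1OC(=O)C[C@H]1CC2=C(C)CCC2(O)C(C)=C
F5 | step 11 | (4R,5S)-5-ethenyl-4-{[5-methyl-2-(prop-1-en-2-yl)cyclopenta-1,4-dien-1-yl]methyl}oxolan-2-one | C=C[C@@H]1OC(=O)C[C@H]1CC2=C(C(C)=C)CC=C2C
F6 | step 11 | 5-[isopropoxy(dimethyl)silyl] derivative of F5 (silicon on the sp3 ring carbon next to the isopropenyl-bearing carbon) | C=C[C@@H]1OC(=O)C[C@H]1CC2=C(C(C)=C)C([Si](C)(C)OC(C)C)C=C2C
F7 | step 11 | cycloadduct of F6 with 3 (as 25, with isopropoxy(dimethyl)silyl on C2) | C=C[C@@H]1OC(=O)C[C@H]1CC3=C(C)[C@@H]4[C@@]5(C(=O)O[C@@H]6C([C@@H](C)CCCOC(C)=O)=C(C)C[C@@H](O[Si](C)(C)C(C)(C)C)[C@H]65)C[C@@]3(C(C)=C)[C@@H]4[Si](C)(C)OC(C)C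
F0 | step 17 | none | none
F0 | step 1 | none | none
F0 | step 20 | none | none
A1 | alternative 1 | C6' ketone of the target skeleton, upper lactone without methylene | C1C(=O)O[C@H]2C[C@H](C)[C@@]34C[C@]5(C(=O)O[C@@H]6CC(C)=C([C@@H](C)CCCOC(C)=O)C(=O)[C@@H]65)[C@@H](C(C)=C3C[C@H]12)[C@H]4OC(C)=O
A2 | alternative 2 | norbornene C2 alcohol with hydroxyl over C4=C5, C6' tert-butyldimethylsilyl ether, upper lactone without methylene | C1C(=O)O[C@H]2C[C@H](C)[C@@]34C[C@]5(C(=O)O[C@@H]6CC(C)=C([C@@H](C)CCCOC(C)=O)[C@@H](O[Si](C)(C)C(C)(C)C)[C@@H]65)[C@@H](C(C)=C3C[C@H]12)[C@H]4O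
A3 | alternative 3 | 13'-hydroxy derivative of the target | C=C1C(=O)O[C@H]2C[C@H](C)[C@@]34[C@H](O)[C@]5(C(=O)O[C@@H]6CC(C)=C([C@@H](C)CCCOC(C)=O)[C@@H](O)[C@@H]65)[C@@H](C(C)=C3C[C@H]12)[C@H]4OC(C)=O
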